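The data were computed on assumed constants; scatter was added.

The easy step came first. On Tuesday's run each substrate had already dropped to 25.5% of the charge by 1.50 h, and it then sank slowly to 21.8% by 12.0 h. I set that early drop aside and looked at the slow part.

| flask | left-handed substrate | right-handed substrate | solid reagent | remark | time |
|---|---|---|---|---|---|
| Thursday's | 0.20 M | 0.20 M | 1.5 equiv | run made earlier |  |
| Tuesday's | 0.20 M | 0.20 M | 3.3 equiv | run made earlier |  |
| Sunday's | 0.10 M | 0.10 M | 2.2 equiv | run made earlier |  |
| flask | 0.20 M | 0.20 M | 2.20 equiv |  | 15 h |

| run | time / h | left-handed substrate / % | right-handed substrate / % | left-handed product / % |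
|---|---|---|---|---|
| Thursday's | 3.00 | 25.8 | 24.5 | 1.0 |
| Thursday's | 6.00 | 23.4 | 24.8 | 3.6 |
| Thursday's | 10.0 | 22.2 | 22.2 | 6.2 |
| Thursday's | 12.0 | 21.7 | 21.2 | 6.5 |
| Tuesday's | 1.50 | 25.5 | 25.5 | 0.9 |
| Tuesday's | 4.00 | 24.7 | 25.2 | 2.3 |
| Tuesday's | 8.00 | 23.3 | 24.2 | 4.7 |
| Tuesday's | 12.0 | 21.8 | 21.9 | 7.4 |
| Sunday's | 1.50 | 25.5 | 25.9 | 1.4 |
| Sunday's | 4.00 | 24.5 | 25.5 | 2.3 |
| Sunday's | 8.00 | 22.9 | 23.9 | 4.9 |
| Sunday's | 12.0 | 21.4 | 21.6 | 8.4 |

(standard deviation of a reading: 0.5 percentage points)

- partner is single-handed; left-handed substrate and right-handed substrate are mirror images of each other, charged as a racemate, each of them at the stated concentration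
- given per volume of solution although it is solid: solid reagent
- the earlier runs were read with a standard deviation of 0.5 percentage points
- at the start none of the solid reagent is in solution
- what has gone into achiral form counts as reacted
- an excess is the difference of the two amounts in percent of their sum
- an excess is below zero if the other one leads
- the handed part of partner does not stay in what it makes, so the products of the two hands are mirror images too

- part of the left-handed substrate and right-handed substrate charged together that has reacted at 15 h
- excess of left-handed product over right-handed product in the product at 15 h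
- excess of right-handed substrate over left-handed substrate among what is left of the two at 15 h

On Tuesday's run left-handed product rose from 0.9% to 7.4%, which gave 0.00619 h⁻¹. This is the product pace: the gain of left-handed product per hour, as a fraction of both substrates charged.

Thursday's run, with less solid reagent, gave 0.00611 h⁻¹. Sunday's run, at lower concentration, gave 0.00667 h⁻¹.

The weak link was Thursday's late stall, which might have bent the line. A steady rise from 10.0 h to 12.0 h on Thursday's run came to 1.2 percentage points, but the readings rose 0.3 points, so they fell 0.92 points short. Each of those two readings carried a scatter of 0.5 points, so I took the stall as unproven. So I kept the line straight.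

Carried to 15 h, it gave 9.26% left-handed product. The two substrates together fell by 0.00695 h⁻¹, so I committed to 58.4% reacted. Right-handed product was never read, so I put no number on its excess.

The forecast gave 60% reacted, 68% product excess and 1% substrate excess, taking the late sag as “a small amount of right-handed product”, and so it named a product excess where I named none.

The flask gave 59.6% reacted, 94.7% product excess and 0.365% substrate excess.

    partner + left-handed substrate → left-handed product (k = 2.30 × 10⁻⁴ M⁻¹ s⁻¹)
    partner + right-handed substrate → right-handed product (k = 6.20 × 10⁻⁶ M⁻¹ s⁻¹)
    left-handed substrate ⇌ achiral form (K = 1.80, k = 0.00120 s⁻¹)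
    right-handed substrate ⇌ achiral form (K = 1.80, k = 0.00120 s⁻¹)
    achiral form → waste (k = 6.00 × 10⁻⁶ s⁻¹)
    partner → decomposed reagent (k = 6.90 × 10⁻⁵ s⁻¹)
    solid reagent ⇌ partner, rate k7*(cs7 - [partner]) while solid is left; crystals form when [partner] > cs7 (solubility = 0.110 M, k = 4.90 × 10⁻⁵ s⁻¹)

In the flask, exchange had put 46.5% into achiral form by 1.50 h, while solid reagent dissolved slowly and partner stood at 0.0203 M. From 7.50 h to 15 h partner stayed near 0.0391 M, and this dynamic kinetic resolution gave 9.49% left-handed product against 0.258% right-handed, while waste reached 13.5%. That is 0.00633 h⁻¹ averaged over the run, against the product pace of 0.00619 h⁻¹. The neighbour flask with 5.50 equiv of solid reagent ended at 9.49% left-handed product, also 0.00633 h⁻¹.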